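## The problem

The target (30) carries two 7-hydroxychromans on one central ring D: chroman 1 is bonded through C4 to D1, chroman 2 through C3' to the neighbouring D6, with OMe at D2 and OH at D4. Chroman 1 also bears ring B (2-hydroxy-4,5-dimethoxyphenyl) at C3, so C3 and C4 are vicinal, trans, aryl-bearing stereocentres; read from the structure they are 3R,4S, and C3' is R. C3 and C4 can control each other, since the trans diequatorial arrangement is the stable one. C3' lies three bonds from C4 across ring D and cannot be relied on for induction, so it must be made enantiopure on its own and the C3/C4 pair then set by a reagent that overrides it. Ring D is 1,2,3,5-tetrasubstituted with two different oxygen groups and two different carbon groups on adjacent positions, which makes regiocontrol on this ring the main constitutional problem. The four phenols sit on electron-rich rings that are easily oxidised, and any oxygenated C4 ionises readily under acid, so the phenols travel as benzyl ethers and strong acid or oxidants are kept out of the late stages. The key step is possible because O1, C8a, C4a and C4 with ring A make up an ortho-quinone methide whose C4 is stabilised by ortho/para oxygen donors on rings A and D, while C2, C3 and ring B make up an arylacetaldehyde. The pyran ring of chroman 1 is therefore a formal [4+2] adduct of these two units.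

## Retrosynthesis

**End game.** Target 30 is traced back to its tetrabenzyl ether 29 (four O–benzyl bonds) and 29 to the C2 lactol 27 (one C2–OH bond). Benzyl is used on all four phenols so that a single neutral hydrogenolysis ends the route without touching the methyl ethers or C3/C4; acetal or silyl groups would require acid or fluoride on an air-sensitive tetraphenol. Keeping C2 at the aldehyde oxidation level costs one ionic reduction but makes the pyran a hemiacetal that can be built from a phenol and an aldehyde. The forward steps must remove the anomeric hydroxyl without disturbing C3.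

**Key disconnection.** In 27 the C3–C4 and O1–C2 bonds are cut together, giving the ortho-hydroxybenzhydrol 20 (ring A, ring D and the complete chroman 2) and the ring B arylacetaldehyde 24. The neighbouring cuts are weaker:
- Cutting C4–D1 asks ring D, which has three nucleophilic positions, to react at its most hindered one.
- Cutting C3–ring B needs an α-arylation with an ortho-oxygenated aryl halide beside a crowded C4.
- Cutting only O1–C2 leaves both stereocentres to be made in an open chain.

The chosen cut removes one ring, two skeletal bonds and both vicinal stereocentres, and the small fragment is three steps from a commercial aldehyde. The forward reaction must form the ring A quinone methide from 20 under conditions in which an enamine survives, add the enamine of 24 at C4 under catalyst control, and close the hemiacetal. Either carbinol epimer of 20 serves, because C4 becomes trigonal.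

**Benzhydrol.** In 20 the D1–C4 bond is cut, giving aryl bromide 17 (as its aryllithium) and the purchasable salicylaldehyde 9 (as its phenoxide). The reverse polarity (ring D aldehyde plus metallated ring A) would add a formylation and a phenol protection/deprotection at the stage of the acid-labile benzhydrol. The forward step asks for bromine–lithium exchange at a position flanked by OMe and the chroman, then addition to a phenoxide-deactivated aldehyde.

**Chroman 2.** In 17 the O1'–C2' bond is cut to the phenol alcohol 16, which comes from the acetal-protected alcohol 15 and the imide 14. In 14 the C3'–C4' bond is cut to the acyl oxazolidinone 8 and the benzylic bromide 12. This places the only stereocentre of chroman 2 alpha to a carbonyl, where an auxiliary controls it reliably. An asymmetric hydrogenation of an isoflavene would have to tolerate the aryl bromide and an ortho,ortho'-substituted aryl group. Because the D1 bromine must survive to the benzhydrol stage, no hydrogenolysis or palladium chemistry is used before then; the ring E phenol (the benzo ring of chroman 2) is therefore masked as a methoxymethyl ether, orthogonal to benzyl.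

**Ring D pattern.** Imide 8 is cut at the N–acyl bond to acid 5 and auxiliary 6. Acid 5 goes back through ester 4, the mono-benzyl ether 3 and the bromoresorcinol 2 to the symmetric ester 1. The pattern is fixed on this simple ester, before a second electron-rich ring is present. Bromination of the symmetric resorcinol has only one constitutional competitor (the position between the hydroxyls), and the bromine then differentiates the hydroxyls (para versus ortho to Br) for benzylation and methylation. Bromination at the isoflavan stage would have to distinguish ring D from the equally activated ring E.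

**Small fragments.** Bromide 12 comes from 9 through the acetal 10 and the alcohol 11, so 9 supplies both ring A and ring E. Aldehyde 24 comes from the commercial aldehyde 21 by benzylation (22) and one-carbon homologation through enol ether 23.

## Roads not taken

**Alternative 1:** Both carbon–carbon bonds to ring D (D6–C3' and D1–C4) are cut at once. Forward, fluoride-induced elimination of silyl aryl triflate A3 releases aryne A4, which inserts into the acyl–α-carbon bond of β-ketoester A2 to give benzophenone A1.
- Merits: it is highly convergent and needs no organolithium. The usual bias of 3-alkoxyarynes sends the enolate carbon to the position remote from OMe and the acyl group next to it, which is the required regiochemistry.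
- Weak points: C3' is formed racemic as an epimerisable α-aryl ester. A2 is an α-substituted, hindered insertion partner, so simple α-arylation or O-arylation can compete. A3 needs its own multistep synthesis with the same OMe/OBn differentiation. After A1, chroman 2 must still be closed and the ketone reduced, which gives only the skeleton of 20 without control at C3'.
- Comparison: for assembling ring D this road is more convergent than the chosen one. The chosen plan sets against that an auxiliary-controlled C3' and a catalyst-controlled C3/C4 pair, at the price of a longer linear sequence.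

**Alternative 2:** Ring D itself is cut at D1–D2 and D5–D6. Forward, diene A7 adds across the alkyne of ynone A6 (alkyne carbons become D1 and D6), and loss of methanol and the silyl group aromatises to benzophenone A5.
- Merits: the OMe and OH of ring D arrive differentiated and regiospecifically, with no electrophilic substitution or hydroxyl differentiation. C3' is already in place, and A5 could be taken on to 20 by benzylation, acetal removal and carbonyl reduction, feeding the same annulation.
- Weak points: the stereocentre of A6 is propargylic to an ynone and can isomerise through the allenyl ketone. Enantiopure A6 needs an auxiliary route plus an alkyne homologation. A disubstituted ynone needs heat with the sensitive diene A7. The acetal must be removed before the ketone is reduced.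
- Comparison: on ring D regiocontrol this road is better than the chosen plan, whose steps 1 and 2 rest on selectivity. The chosen plan sets against that a configurationally robust C3', fewer steps from commercial materials and only routine reactions before the key step.

**Alternative 3:** The C8a–O1 bond is cut. Forward, peracid oxidation of indanone A9 with migration of the ring A carbon gives dihydrocoumarin A8.
- Merits: C4 is set earlier and independently by a well-established asymmetric construction of 3-arylindanones. C3 could later be introduced trans under substrate control. The hindered intermolecular union and the sensitive arylacetaldehyde are both avoided.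
- Weak points: in A9 the migrating carbon is meta to the benzyloxy group and gets no resonance assistance, while the peracid faces three very electron-rich arenes. After A8 the ring B aryl group must still be attached to a lactone enolate with an ortho-alkoxy aryl electrophile, and the lactone carbonyl reduced to the C2 methylene. A9, with the chroman-bearing aryl group, is itself long to make.
- Comparison: for C4 alone this road is at least as secure as the chosen plan. The chosen plan sets against that the formation of two bonds and both stereocentres in one step, and a two-step end game.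

Key step: step 17

Remarks on the chemistry: the descriptors (3R,4S) for chroman 1 and (3R) for C3' are derived from the target structure. Compound 9 is treated as purchasable; it is otherwise one selective benzylation away from 2,4-dihydroxybenzaldehyde. Ring E denotes the benzo ring of chroman 2.

## Route

Step 1
Reactants: 1 methyl 2-(3,5-dihydroxyphenyl)acetate
Product: 2 methyl 2-(2-bromo-3,5-dihydroxyphenyl)acetate
Conditions: NBS (1.0 equiv), CH2Cl2–MeCN, −40 °C to 0 °C
Reagents that add atoms: N-bromosuccinimide, O=C1CCC(=O)N1Br
Why: Electrophilic aromatic bromination of a 5-substituted resorcinol; the two equivalent positions next to the side chain are para to one hydroxyl and ortho to the other and should react ahead of the position between the hydroxyls, and one equivalent at low temperature limits dibromination.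

Step 2
Reactants: 2 methyl 2-(2-bromo-3,5-dihydroxyphenyl)acetate
Product: 3 methyl 2-[5-(benzyloxy)-2-bromo-3-hydroxyphenyl]acetate
Conditions: BnBr (1.0 equiv), K2CO3 (1.05 equiv), acetone, rt
Reagents that add atoms: benzyl bromide, BrCc1ccccc1
Why: Williamson etherification; as with 4-bromoresorcinol, the hydroxyl para to bromine should be alkylated first because the ortho hydroxyl is flanked by bromine and its phenoxide is less nucleophilic, and dibenzyl ether and unreacted 2 are separable.

Step 3
Reactants: 3 methyl 2-[5-(benzyloxy)-2-bromo-3-hydroxyphenyl]acetate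
Product: 4 methyl 2-[5-(benzyloxy)-2-bromo-3-methoxyphenyl]acetate
Conditions: MeI, K2CO3, DMF, rt
Reagents that add atoms: iodomethane, CI
Why: Williamson methylation of the one remaining phenol; no selectivity question arises and carbonate is too weak to alkylate the ester alpha carbon.

Step 4
Reactants: 4 methyl 2-[5-(benzyloxy)-2-bromo-3-methoxyphenyl]acetate
Product: 5 2-[5-(benzyloxy)-2-bromo-3-methoxyphenyl]acetic acid
Conditions: LiOH·H2O, THF–H2O, rt; then 1 M HCl
Reagents that add atoms: lithium hydroxide, [Li+].[OH-]
Why: Saponification of an unhindered aliphatic methyl ester; the aryl bromide and the ethers are inert.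

Step 5
Reactants: 5 2-[5-(benzyloxy)-2-bromo-3-methoxyphenyl]acetic acid; 6 (4R)-4-benzyl-1,3-oxazolidin-2-one
Product: 8 (4R)-4-benzyl-3-{2-[5-(benzyloxy)-2-bromo-3-methoxyphenyl]acetyl}-1,3-oxazolidin-2-one, via mixed pivalic anhydride 7 (not isolated)
Conditions: PivCl, Et3N, THF, −20 °C; then LiCl, 6, −20 °C to rt
Reagents that add atoms: none
Why: N-Acylation of the oxazolidinone through the mixed anhydride, which is attacked at the less hindered arylacetyl carbonyl; the LiCl/amine variant avoids a strong base next to the aryl bromide.

Step 6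
Reactants: 9 4-(benzyloxy)-2-hydroxybenzaldehyde
Product: 10 4-(benzyloxy)-2-(methoxymethoxy)benzaldehyde
Conditions: MOMCl, i-Pr2NEt, CH2Cl2, 0 °C to 40 °C
Reagents that add atoms: chloromethyl methyl ether, COCCl
Why: Acetal protection of the hydrogen-bonded phenol by O-alkylation; the methoxymethyl ether is orthogonal to the benzyl ethers and to the aryl bromide used later.

Step 7
Reactants: 10 4-(benzyloxy)-2-(methoxymethoxy)benzaldehyde
Product: 11 [4-(benzyloxy)-2-(methoxymethoxy)phenyl]methanol
Conditions: NaBH4, MeOH–THF, 0 °C
Reagents that add atoms: none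
Why: Borohydride reduction of an aromatic aldehyde to the benzylic alcohol.

Step 8
Reactants: 11 [4-(benzyloxy)-2-(methoxymethoxy)phenyl]methanol
Product: 12 4-(benzyloxy)-1-(bromomethyl)-2-(methoxymethoxy)benzene
Conditions: CBr4, PPh3, CH2Cl2, 0 °C; short silica plug, used at once
Reagents that add atoms: carbon tetrabromide, BrC(Br)(Br)Br
Why: Appel bromination under neutral conditions, which spares the acetal; the electron-rich benzylic bromide is labile and is therefore not stored.

Step 9
Reactants: 8 (4R)-4-benzyl-3-{2-[5-(benzyloxy)-2-bromo-3-methoxyphenyl]acetyl}-1,3-oxazolidin-2-one; 12 4-(benzyloxy)-1-(bromomethyl)-2-(methoxymethoxy)benzene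
Product: 14 (4R)-4-benzyl-3-{(2R)-3-[4-(benzyloxy)-2-(methoxymethoxy)phenyl]-2-[5-(benzyloxy)-2-bromo-3-methoxyphenyl]propanoyl}-1,3-oxazolidin-2-one, via sodium enolate 13 (not isolated)
Conditions: NaN(SiMe3)2 (1.1 equiv), THF, −78 °C; then 12, −78 °C to −40 °C; aq. NH4Cl
Reagents that add atoms: none
Why: Evans asymmetric alkylation; the chelated Z-enolate 13 is alkylated by the reactive benzylic bromide on the face opposite the C4 benzyl group of the (4R)-auxiliary, which should set the future C3' as R, and a cold quench with little excess base protects the new α-aryl centre.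

Step 10
Reactants: 14 (4R)-4-benzyl-3-{(2R)-3-[4-(benzyloxy)-2-(methoxymethoxy)phenyl]-2-[5-(benzyloxy)-2-bromo-3-methoxyphenyl]propanoyl}-1,3-oxazolidin-2-one
Product: 15 (2R)-3-[4-(benzyloxy)-2-(methoxymethoxy)phenyl]-2-[5-(benzyloxy)-2-bromo-3-methoxyphenyl]propan-1-ol
Conditions: LiBH4, THF–MeOH, 0 °C
Reagents that add atoms: none
Why: Reductive cleavage of the imide at the exocyclic carbonyl gives the primary alcohol and returns the auxiliary; the mild hydride should neither epimerise the α-aryl centre nor touch the aryl bromide.

Step 11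
Reactants: 15 (2R)-3-[4-(benzyloxy)-2-(methoxymethoxy)phenyl]-2-[5-(benzyloxy)-2-bromo-3-methoxyphenyl]propan-1-ol
Product: 16 5-(benzyloxy)-2-{(2R)-2-[5-(benzyloxy)-2-bromo-3-methoxyphenyl]-3-hydroxypropyl}phenol
Conditions: conc. HCl (cat.), MeOH, 50 °C
Reagents that add atoms: none
Why: Acid-catalysed acetal exchange with methanol removes the methoxymethyl group; benzyl and methyl ethers, the aryl bromide and the stereocentre are not affected.

Step 12
Reactants: 16 5-(benzyloxy)-2-{(2R)-2-[5-(benzyloxy)-2-bromo-3-methoxyphenyl]-3-hydroxypropyl}phenol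
Product: 17 (3R)-7-(benzyloxy)-3-[5-(benzyloxy)-2-bromo-3-methoxyphenyl]chromane
Conditions: PPh3, DIAD, THF, 0 °C to rt
Reagents that add atoms: none
Why: Intramolecular Mitsunobu etherification; the phenol displaces the activated primary alcohol (6-exo-tet) to close chroman 2, and the stereocentre is not involved.

Step 13
Reactants: 17 (3R)-7-(benzyloxy)-3-[5-(benzyloxy)-2-bromo-3-methoxyphenyl]chromane; 9 4-(benzyloxy)-2-hydroxybenzaldehyde
Product: 20 5-(benzyloxy)-2-[{4-(benzyloxy)-2-[(3R)-7-(benzyloxy)chroman-3-yl]-6-methoxyphenyl}(hydroxy)methyl]phenol (either carbinol epimer), via aryllithium 18 (not isolated), via sodium phenoxide 19 (not isolated)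
Conditions: 17, n-BuLi (1.05 equiv), THF, −78 °C; separately 9 (1.5 equiv), NaH, THF, 0 °C; combine at −78 °C, warm to 0 °C; aq. NH4Cl; chromatography on Et3N-deactivated silica
Reagents that add atoms: none
Why: Bromine–lithium exchange followed by 1,2-addition of the aryllithium to the aldehyde; converting the salicylaldehyde to its phenoxide beforehand keeps the valuable aryllithium from being protonated, as in the standard preparation of ortho-hydroxybenzhydrols. The new carbinol centre is formed unselectively, which is immaterial because it is planarised in step 17.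

Step 14
Reactants: 21 2-hydroxy-4,5-dimethoxybenzaldehyde
Product: 22 2-(benzyloxy)-4,5-dimethoxybenzaldehyde
Conditions: BnBr, K2CO3, DMF, 60 °C
Reagents that add atoms: benzyl bromide, BrCc1ccccc1
Why: Williamson benzylation of the single phenol.

Step 15
Reactants: 22 2-(benzyloxy)-4,5-dimethoxybenzaldehyde
Product: 23 1-(benzyloxy)-4,5-dimethoxy-2-(2-methoxyethenyl)benzene (E/Z mixture)
Conditions: Ph3P(CH2OMe)Cl, KOtBu, THF, 0 °C to rt
Reagents that add atoms: (methoxymethyl)triphenylphosphonium chloride, COC[P+](c1ccccc1)(c1ccccc1)c1ccccc1.[Cl-]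
Why: Wittig methoxymethylenation, the standard one-carbon homologation of an aromatic aldehyde; the alkene geometry is irrelevant.

Step 16
Reactants: 23 1-(benzyloxy)-4,5-dimethoxy-2-(2-methoxyethenyl)benzene (E/Z mixture)
Product: 24 2-[2-(benzyloxy)-4,5-dimethoxyphenyl]acetaldehyde
Conditions: 2 M HCl, THF, rt; used directly
Reagents that add atoms: water, O
Why: Acid hydrolysis of the enol ether gives the arylacetaldehyde, which is used without storage because such aldehydes enolise and self-condense.

Step 17
Reactants: 20 5-(benzyloxy)-2-[{4-(benzyloxy)-2-[(3R)-7-(benzyloxy)chroman-3-yl]-6-methoxyphenyl}(hydroxy)methyl]phenol; 24 2-[2-(benzyloxy)-4,5-dimethoxyphenyl]acetaldehyde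
Product: 27 (3R,4S)-7-(benzyloxy)-4-{4-(benzyloxy)-2-[(3R)-7-(benzyloxy)chroman-3-yl]-6-methoxyphenyl}-3-[2-(benzyloxy)-4,5-dimethoxyphenyl]chroman-2-ol (anomeric mixture at C2), via ortho-quinone methide 25 (not isolated), via enamine 26 (not isolated)
Conditions: 24 (1.5 equiv), (R)-α,α-diphenylprolinol trimethylsilyl ether (20 mol%), PhCO2H (20 mol%), CH2Cl2, rt
Reagents that add atoms: none
Why: The weak acid ionises the doubly donor-stabilised benzhydrol 20 to ortho-quinone methide 25 while the amine condenses with 24 to the E-enamine 26; the enamine carbon adds to the methide carbon (C3–C4 bond, Michael addition) with rearomatisation of ring A, the freed phenol adds to the iminium or aldehyde carbon (O1–C2 bond), and hydrolysis returns the catalyst. The closest known reaction type is the aminocatalytic formal [4+2] annulation of aldehydes with ortho-quinone methides generated in situ from ortho-hydroxybenzhydrols, which gives 3,4-trans chroman-2-ols. The pyran ring closes by 6-exo-trig hemiacetalisation after the intermolecular carbon–carbon bond formation. C3 is set by the catalyst: the diphenyl(silyloxy)methyl group of the (R)-pyrrolidine shields one enamine face, so attack from the open face should give 3R, the mirror image of the sense known for the (S)-catalyst once the priority change caused by the α-aryl group is taken into account. C4 is set by relative topicity: in the open, synclinal transition state with the methide oxygen near the enamine nitrogen terminus, rings B and D lie anti, which should give 4S; this trans lactol is also the diequatorial, thermodynamically preferred one, so reversible ring opening does not erode it. The step needs chemoselectivity for the ring A methide, which is secured because only the ring A phenol is free and the ring D oxygen para to the carbinol is benzylated, and regioselectivity, which is inherent in the polarised methide. It also needs the catalyst to override the resident C3' centre, which is a spectator but sits ortho to the reacting carbon. C2 forms as an anomeric mixture that disappears in step 18.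

Step 18
Reactants: 27 (3R,4S)-7-(benzyloxy)-4-{4-(benzyloxy)-2-[(3R)-7-(benzyloxy)chroman-3-yl]-6-methoxyphenyl}-3-[2-(benzyloxy)-4,5-dimethoxyphenyl]chroman-2-ol (anomeric mixture at C2)
Product: 29 (3R,4S)-7-(benzyloxy)-4-{4-(benzyloxy)-2-[(3R)-7-(benzyloxy)chroman-3-yl]-6-methoxyphenyl}-3-[2-(benzyloxy)-4,5-dimethoxyphenyl]chromane, via oxocarbenium ion 28 (not isolated)
Conditions: Et3SiH, BF3·OEt2, CH2Cl2, −78 °C to −30 °C
Reagents that add atoms: none
Why: Ionic reduction of a lactol; the Lewis acid removes the anomeric hydroxyl and the silane delivers hydride to the oxocarbenium carbon, which becomes the C2 methylene, and the low temperature is chosen to suppress proton loss from C3.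

Step 19
Reactants: 29 (3R,4S)-7-(benzyloxy)-4-{4-(benzyloxy)-2-[(3R)-7-(benzyloxy)chroman-3-yl]-6-methoxyphenyl}-3-[2-(benzyloxy)-4,5-dimethoxyphenyl]chromane
Product: 30 (3R,4S)-3-(2-hydroxy-4,5-dimethoxyphenyl)-4-{4-hydroxy-2-[(3R)-7-hydroxychroman-3-yl]-6-methoxyphenyl}chroman-7-ol
Conditions: H2 (1 atm), 10% Pd/C, EtOAc–MeOH, rt
Reagents that add atoms: none
Why: Hydrogenolysis of four aryl benzyl ethers under neutral conditions; the chroman C–O bonds are not benzylic and the methyl ethers and stereocentres are untouched.

## Compound list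

1 | methyl 2-(3,5-dihydroxyphenyl)acetate | COC(=O)Cc1cc(O)cc(O)c1 | starting material
2 | methyl 2-(2-bromo-3,5-dihydroxyphenyl)acetate | COC(=O)Cc1cc(O)cc(O)c1Br | intermediate
3 | methyl 2-[5-(benzyloxy)-2-bromo-3-hydroxyphenyl]acetate | COC(=O)Cc1cc(OCc2ccccc2)cc(O)c1Br | intermediate
4 | methyl 2-[5-(benzyloxy)-2-bromo-3-methoxyphenyl]acetate | COC(=O)Cc1cc(OCc2ccccc2)cc(OC)c1Br | intermediate
5 | 2-[5-(benzyloxy)-2-bromo-3-methoxyphenyl]acetic acid | OC(=O)Cc1cc(OCc2ccccc2)cc(OC)c1Br | intermediate
6 | (4R)-4-benzyl-1,3-oxazolidin-2-one | O=C1N[C@H](Cc2ccccc2)CO1 | starting material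
7 | mixed anhydride of 5 with pivalic acid | CC(C)(C)C(=O)OC(=O)Cc1cc(OCc2ccccc2)cc(OC)c1Br | intermediate
8 | (4R)-4-benzyl-3-{2-[5-(benzyloxy)-2-bromo-3-methoxyphenyl]acetyl}-1,3-oxazolidin-2-one | COc1cc(OCc2ccccc2)cc(CC(=O)N2[C@H](Cc3ccccc3)COC2=O)c1Br | intermediate
9 | 4-(benzyloxy)-2-hydroxybenzaldehyde | O=Cc1ccc(OCc2ccccc2)cc1O | starting material
10 | 4-(benzyloxy)-2-(methoxymethoxy)benzaldehyde | COCOc1cc(OCc2ccccc2)ccc1C=O | intermediate
11 | [4-(benzyloxy)-2-(methoxymethoxy)phenyl]methanol | COCOc1cc(OCc2ccccc2)ccc1CO | intermediate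
12 | 4-(benzyloxy)-1-(bromomethyl)-2-(methoxymethoxy)benzene | COCOc1cc(OCc2ccccc2)ccc1CBr | intermediate
13 | sodium (Z)-enolate of imide 8 | COc1cc(OCc2ccccc2)cc(/C=C(\[O-])N2[C@H](Cc3ccccc3)COC2=O)c1Br.[Na+] | intermediate
14 | (4R)-4-benzyl-3-{(2R)-3-[4-(benzyloxy)-2-(methoxymethoxy)phenyl]-2-[5-(benzyloxy)-2-bromo-3-methoxyphenyl]propanoyl}-1,3-oxazolidin-2-one | COc1cc(OCc2ccccc2)cc([C@@H](Cc2ccc(OCc3ccccc3)cc2OCOC)C(=O)N2[C@H](Cc3ccccc3)COC2=O)c1Br | intermediate
15 | (2R)-3-[4-(benzyloxy)-2-(methoxymethoxy)phenyl]-2-[5-(benzyloxy)-2-bromo-3-methoxyphenyl]propan-1-ol | COc1cc(OCc2ccccc2)cc([C@@H](Cc2ccc(OCc3ccccc3)cc2OCOC)CO)c1Br | intermediate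
16 | 5-(benzyloxy)-2-{(2R)-2-[5-(benzyloxy)-2-bromo-3-methoxyphenyl]-3-hydroxypropyl}phenol | COc1cc(OCc2ccccc2)cc([C@@H](Cc2ccc(OCc3ccccc3)cc2O)CO)c1Br | intermediate
17 | (3R)-7-(benzyloxy)-3-[5-(benzyloxy)-2-bromo-3-methoxyphenyl]chromane | COc1cc(OCc2ccccc2)cc([C@@H]2COc3cc(OCc4ccccc4)ccc3C2)c1Br | intermediate
18 | {4-(benzyloxy)-2-[(3R)-7-(benzyloxy)chroman-3-yl]-6-methoxyphenyl}lithium | COc1cc(OCc2ccccc2)cc([C@@H]2COc3cc(OCc4ccccc4)ccc3C2)c1[Li] | intermediate
19 | sodium 5-(benzyloxy)-2-formylphenoxide | [Na+].[O-]c1cc(OCc2ccccc2)ccc1C=O | intermediate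
20 | 5-(benzyloxy)-2-[{4-(benzyloxy)-2-[(3R)-7-(benzyloxy)chroman-3-yl]-6-methoxyphenyl}(hydroxy)methyl]phenol (either carbinol epimer) | Oc1cc(OCc2ccccc2)ccc1C(O)c1c(OC)cc(OCc2ccccc2)cc1[C@@H]1COc2cc(OCc3ccccc3)ccc2C1 | intermediate
21 | 2-hydroxy-4,5-dimethoxybenzaldehyde | COc1cc(O)c(C=O)cc1OC | starting material
22 | 2-(benzyloxy)-4,5-dimethoxybenzaldehyde | COc1cc(OCc2ccccc2)c(C=O)cc1OC | intermediate
23 | 1-(benzyloxy)-4,5-dimethoxy-2-(2-methoxyethenyl)benzene (E/Z mixture) | COC=Cc1cc(OC)c(OC)cc1OCc1ccccc1 | intermediate
24 | 2-[2-(benzyloxy)-4,5-dimethoxyphenyl]acetaldehyde | COc1cc(OCc2ccccc2)c(CC=O)cc1OC | intermediate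
25 | 3-(benzyloxy)-6-[{4-(benzyloxy)-2-[(3R)-7-(benzyloxy)chroman-3-yl]-6-methoxyphenyl}methylidene]cyclohexa-2,4-dien-1-one (ortho-quinone methide, alkene geometry not fixed) | O=C1C=C(OCc2ccccc2)C=CC1=Cc1c(OC)cc(OCc2ccccc2)cc1[C@@H]1COc2cc(OCc3ccccc3)ccc2C1 | intermediate
26 | (2R)-1-{(E)-2-[2-(benzyloxy)-4,5-dimethoxyphenyl]ethenyl}-2-[diphenyl(trimethylsilyloxy)methyl]pyrrolidine | COc1cc(OCc2ccccc2)c(/C=C/N2CCC[C@@H]2C(O[Si](C)(C)C)(c2ccccc2)c2ccccc2)cc1OC | intermediate
27 | (3R,4S)-7-(benzyloxy)-4-{4-(benzyloxy)-2-[(3R)-7-(benzyloxy)chroman-3-yl]-6-methoxyphenyl}-3-[2-(benzyloxy)-4,5-dimethoxyphenyl]chroman-2-ol (anomeric mixture) | COc1cc(OCc2ccccc2)c(cc1OC)[C@@H]1C(O)Oc2cc(OCc3ccccc3)ccc2[C@H]1c1c(OC)cc(OCc2ccccc2)cc1[C@@H]1COc2cc(OCc3ccccc3)ccc2C1 | intermediate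
28 | (3R,4S)-3,4-dihydrochromenylium (oxocarbenium) ion derived from 27 | COc1cc(OCc2ccccc2)c(cc1OC)[C@@H]1C=[O+]c2cc(OCc3ccccc3)ccc2[C@H]1c1c(OC)cc(OCc2ccccc2)cc1[C@@H]1COc2cc(OCc3ccccc3)ccc2C1 | intermediate
29 | (3R,4S)-7-(benzyloxy)-4-{4-(benzyloxy)-2-[(3R)-7-(benzyloxy)chroman-3-yl]-6-methoxyphenyl}-3-[2-(benzyloxy)-4,5-dimethoxyphenyl]chromane | COc1cc(OCc2ccccc2)c(cc1OC)[C@@H]1COc2cc(OCc3ccccc3)ccc2[C@H]1c1c(OC)cc(OCc2ccccc2)cc1[C@@H]1COc2cc(OCc3ccccc3)ccc2C1 | intermediate
30 | (3R,4S)-3-(2-hydroxy-4,5-dimethoxyphenyl)-4-{4-hydroxy-2-[(3R)-7-hydroxychroman-3-yl]-6-methoxyphenyl}chroman-7-ol | COc1cc(O)c([C@@H]2COc3cc(O)ccc3[C@H]2c2c(OC)cc(O)cc2[C@@H]2COc3cc(O)ccc3C2)cc1OC | target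

## Step count and risks

Total: 19 steps. Longest linear sequence: 13 steps (steps 1–5, 9–13 and 17–19, from compound 1).

**Step 17 (key step).** The carbon–carbon bond may form slowly because the methide carbon carries an aryl group substituted at both ortho positions, so that the methide oligomerises or returns to 20 before the bulky catalyst-bound enamine reaches it. Facial control may also be incomplete if the C3' centre, ortho to the reacting carbon, opposes the catalyst, and the arylacetaldehyde can self-condense. Fallback, from 24 and 20, returning at 27: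
- Aldehyde 24 is condensed with pyrrolidine over molecular sieves to the small, strongly nucleophilic enamine 1-{(E)-2-[2-(benzyloxy)-4,5-dimethoxyphenyl]ethenyl}pyrrolidine F1.
- F1 is combined with 20 and a little acetic acid in the classical enamine/ortho-quinone methide cycloaddition, which should give the trans 2-(pyrrolidin-1-yl)chroman aminal F2 as two diastereomers.
- Mild aqueous acid hydrolyses F2 to lactol 27 and its (3S,4R) diastereomer F3.
- Because C3' is fixed, 27 and F3 are diastereomers and are separated by chromatography. Stereocontrol is thus replaced by separation, at the cost of up to half the material.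

**Step 2.** Site selectivity between the two hydroxyls may be poor, or dialkylation may dominate. Fallback, from 1, returning at 4:
- Compound 1 is monomethylated (MeI, K2CO3, one equivalent) to methyl 2-(3-hydroxy-5-methoxyphenyl)acetate F4.
- F4 is brominated para to the free hydroxyl with tetrabutylammonium tribromide (Bu4NBr3) to methyl 2-(2-bromo-5-hydroxy-3-methoxyphenyl)acetate F5.
- F5 is benzylated (BnBr, K2CO3) to 4. The bromine position is then defined by the para-directing phenol and not by differential alkylation.

**Step 13.** Addition to the phenoxide-deactivated aldehyde may be incomplete, the aryllithium may be quenched by proton transfer, and the very electron-rich benzhydrol may ionise during work-up. Fallback, from 9 and 17, returning at 20: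
- Aldehyde 9 is allylated (allyl bromide, K2CO3) to 2-(allyloxy)-4-(benzyloxy)benzaldehyde F6.
- Aryllithium 18, made from 17 as before, is added to F6 to give the allyl-protected benzhydrol F7.
- The allyl group is removed with Pd(PPh3)4 (zerovalent palladium) and morpholine under neutral conditions to give 20.

**Step 18.** The oxocarbenium ion may lose the C3 proton to give a 4H-chromene, which would scramble C3 on re-protonation. The Lewis acid may also ionise the electron-rich C4–aryl system or attack a benzyl ether. Fallback, from 27, returning at 29: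
- Lactol 27 is reduced through its open hydroxy aldehyde with NaBH4 (MeOH–THF, 0 °C) to the phenol alcohol (2R,3S)-2-[2-(benzyloxy)-4,5-dimethoxyphenyl]-3-[4-(benzyloxy)-2-hydroxyphenyl]-3-{4-(benzyloxy)-2-[(3R)-7-(benzyloxy)chroman-3-yl]-6-methoxyphenyl}propan-1-ol F8.
- F8 is closed by Mitsunobu etherification (PPh3, DIAD, THF) to 29, the same ring closure already used for chroman 2 and free of any acid.

## Further compounds

F1 | step 17 | 1-{(E)-2-[2-(benzyloxy)-4,5-dimethoxyphenyl]ethenyl}pyrrolidine | COc1cc(OCc2ccccc2)c(/C=C/N2CCCC2)cc1OC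
F2 | step 17 | 1-{7-(benzyloxy)-4-{4-(benzyloxy)-2-[(3R)-7-(benzyloxy)chroman-3-yl]-6-methoxyphenyl}-3-[2-(benzyloxy)-4,5-dimethoxyphenyl]chroman-2-yl}pyrrolidine (3,4-trans, both diastereomers) | COc1cc(OCc2ccccc2)c(cc1OC)C1C(N2CCCC2)Oc2cc(OCc3ccccc3)ccc2C1c1c(OC)cc(OCc2ccccc2)cc1[C@@H]1COc2cc(OCc3ccccc3)ccc2C1
F3 | step 17 | (3S,4R)-7-(benzyloxy)-4-{4-(benzyloxy)-2-[(3R)-7-(benzyloxy)chroman-3-yl]-6-methoxyphenyl}-3-[2-(benzyloxy)-4,5-dimethoxyphenyl]chroman-2-ol | COc1cc(OCc2ccccc2)c(cc1OC)[C@H]1C(O)Oc2cc(OCc3ccccc3)ccc2[C@@H]1c1c(OC)cc(OCc2ccccc2)cc1[C@@H]1COc2cc(OCc3ccccc3)ccc2C1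
F4 | step 2 | methyl 2-(3-hydroxy-5-methoxyphenyl)acetate | COC(=O)Cc1cc(O)cc(OC)c1
F5 | step 2 | methyl 2-(2-bromo-5-hydroxy-3-methoxyphenyl)acetate | COC(=O)Cc1cc(O)cc(OC)c1Br
F6 | step 13 | 2-(allyloxy)-4-(benzyloxy)benzaldehyde | C=CCOc1cc(OCc2ccccc2)ccc1C=O
F7 | step 13 | [2-(allyloxy)-4-(benzyloxy)phenyl]{4-(benzyloxy)-2-[(3R)-7-(benzyloxy)chroman-3-yl]-6-methoxyphenyl}methanol (either carbinol epimer) | C=CCOc1cc(OCc2ccccc2)ccc1C(O)c1c(OC)cc(OCc2ccccc2)cc1[C@@H]1COc2cc(OCc3ccccc3)ccc2C1
F8 | step 18 | (2R,3S)-2-[2-(benzyloxy)-4,5-dimethoxyphenyl]-3-[4-(benzyloxy)-2-hydroxyphenyl]-3-{4-(benzyloxy)-2-[(3R)-7-(benzyloxy)chroman-3-yl]-6-methoxyphenyl}propan-1-ol | COc1cc(OCc2ccccc2)c(cc1OC)[C@H](CO)[C@@H](c1ccc(OCc2ccccc2)cc1O)c1c(OC)cc(OCc2ccccc2)cc1[C@@H]1COc2cc(OCc3ccccc3)ccc2C1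
A1 | alternative 1 | methyl 2-{5-(benzyloxy)-2-[4-(benzyloxy)-2-(methoxymethoxy)benzoyl]-3-methoxyphenyl}-3-[4-(benzyloxy)-2-(methoxymethoxy)phenyl]propanoate (racemic) | COC(=O)C(Cc1ccc(OCc2ccccc2)cc1OCOC)c1cc(OCc2ccccc2)cc(OC)c1C(=O)c1ccc(OCc2ccccc2)cc1OCOC
A2 | alternative 1 | methyl 2-[4-(benzyloxy)-2-(methoxymethoxy)benzyl]-3-[4-(benzyloxy)-2-(methoxymethoxy)phenyl]-3-oxopropanoate (racemic) | COC(=O)C(Cc1ccc(OCc2ccccc2)cc1OCOC)C(=O)c1ccc(OCc2ccccc2)cc1OCOC
A3 | alternative 1 | 5-(benzyloxy)-3-methoxy-2-(trimethylsilyl)phenyl trifluoromethanesulfonate | COc1cc(OCc2ccccc2)cc(OS(=O)(=O)C(F)(F)F)c1[Si](C)(C)C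
A4 | alternative 1 | 5-(benzyloxy)-3-methoxybenzyne | COC1=CC(OCc2ccccc2)=CC#C1
A5 | alternative 2 | [4-(benzyloxy)-2-(methoxymethoxy)phenyl]{2-[(3R)-7-(benzyloxy)chroman-3-yl]-4-hydroxy-6-methoxyphenyl}methanone | COCOc1cc(OCc2ccccc2)ccc1C(=O)c1c(OC)cc(O)cc1[C@@H]1COc2cc(OCc3ccccc3)ccc2C1
A6 | alternative 2 | 1-[4-(benzyloxy)-2-(methoxymethoxy)phenyl]-3-[(3R)-7-(benzyloxy)chroman-3-yl]prop-2-yn-1-one | COCOc1cc(OCc2ccccc2)ccc1C(=O)C#C[C@@H]1COc2cc(OCc3ccccc3)ccc2C1
A7 | alternative 2 | 1,1-dimethoxy-3-(trimethylsilyloxy)buta-1,3-diene | COC(OC)=CC(=C)O[Si](C)(C)C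
A8 | alternative 3 | (4S)-7-(benzyloxy)-4-{4-(benzyloxy)-2-[(3R)-7-(benzyloxy)chroman-3-yl]-6-methoxyphenyl}chroman-2-one | O=C1C[C@H](c2c(OC)cc(OCc3ccccc3)cc2[C@@H]2COc3cc(OCc4ccccc4)ccc3C2)c2ccc(OCc3ccccc3)cc2O1
A9 | alternative 3 | (3S)-6-(benzyloxy)-3-{4-(benzyloxy)-2-[(3R)-7-(benzyloxy)chroman-3-yl]-6-methoxyphenyl}indan-1-one | O=C1C[C@H](c2c(OC)cc(OCc3ccccc3)cc2[C@@H]2COc3cc(OCc4ccccc4)ccc3C2)c2ccc(OCc3ccccc3)cc21
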